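**Assumptions (one line):** Compounds 6, 10 and 11 are purchasable (10 is also one Vilsmeier step from orcinol). Lithiation of 5 is assumed to occur with retention and the aryl 1,2-shift with inversion. On that basis (R)-propylene oxide gives the (R)-target. If the opposite sense is found, use (S)-1 instead.

## Retrosynthetic overview
1. Final step: global O-demethylation of the bis-methyl ether 14.
2. Diarylmethane C–CH2 bond: a photogenerated ortho-quinone methide from salicyl alcohol 13 (ring B) is arylated by the ring C aryl-Bpin 9, under neutral conditions that spare the acid-labile tertiary benzylic alcohol.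
3. Ring A–O–ring B ether: Chan–Lam O-arylation at the 4-OH of orcylaldehyde, then CHO→CH2OH.
4. The only stereocenter is set by a stereospecific lithiation–borylation–oxidation of a secondary TIB ester. That ester comes from (R)-propylene oxide + isopentyl Grignard.
5. No rings are built; three commercial arenes are joined in the order A–O–B, then B–CH2–C.

## Route

**Step 1**
Reactants: 1 (R)-2-methyloxirane [(R)-propylene oxide]; 2 isopentylmagnesium bromide
Product: 3 (R)-6-methylheptan-2-ol
Conditions: CuI (5 mol%), THF, –30 → 0 °C; aq. NH4Cl
Reagents that add atoms: none (the Grignard is reactant 2)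
Why: Cu-catalysed Grignard opening of a terminal epoxide occurs at the CH2 carbon, so the C–O bond at the stereocenter is never broken and (R) is retained.

**Step 2**
Reactants: 3; 4 2,4,6-triisopropylbenzoyl chloride (TIBCl)
Product: 5 (R)-6-methylheptan-2-yl 2,4,6-triisopropylbenzoate
Conditions: n-BuLi, THF, –78 °C; then 4, –78 °C → rt
Reagents that add atoms: none (4 is a reactant)
Why: Acylation of the lithium alkoxide; the stereocenter is untouched. The TIB group both enables α-lithiation and serves as the leaving group later.

**Step 3**
Reactants: 6 4-bromo-1-iodo-2-methoxybenzene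
Product: 7 2-(4-bromo-2-methoxyphenyl)-4,4,5,5-tetramethyl-1,3,2-dioxaborolane
Conditions: i-PrMgCl·LiCl, THF, –40 °C, 1 h; then i-PrOBpin, –40 °C → rt
Reagents that add atoms: i-PrOBpin, CC(C)OB1OC(C)(C)C(C)(C)O1
Why: I/Mg exchange is selective over Br/Mg exchange, and the arylmagnesium is trapped by the borate to give the aryl boronic ester.

**Step 4**
Reactants: 5; 7
Product: 8 (R)-2-(4-bromo-2-methoxyphenyl)-6-methylheptan-2-ol
Conditions: s-BuLi, TMEDA, Et2O, –78 °C, 3 h; add 7 (1.5 equiv), –78 °C, 1 h, then THF, 40 °C, 16 h; then 30% H2O2, 3 M NaOH, 0 °C → rt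
Reagents that add atoms: hydrogen peroxide, OO (NaOH and s-BuLi leave no atoms)
Why: Hoppe/Aggarwal lithiation–borylation. Lithiation occurs with retention and the aryl shifts from the boronate to the carbon with inversion, expelling TIB carboxylate. This gives an enantioenriched tertiary benzylic boronic ester, and stereoretentive oxidation of C–B to C–OH sets the (R) tertiary carbinol with all chirality coming from 1.

**Step 5**
Reactants: 8
Product: 9 (R)-2-[2-methoxy-4-(pinacolboryl)phenyl]-6-methylheptan-2-ol
Conditions: B2pin2 (1.3 equiv), Pd(dppf)Cl2 (3 mol%), KOAc, dioxane, 90 °C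
Reagents that add atoms: bis(pinacolato)diboron, CC1(C)OB(OC1(C)C)B1OC(C)(C)C(C)(C)O1
Why: Miyaura borylation, which tolerates the free tertiary alcohol; the stereocenter is remote from the reacting C–Br bond.

**Step 6**
Reactants: 10 2,4-dihydroxy-6-methylbenzaldehyde (orcylaldehyde); 11 (3-methoxy-5-methylphenyl)boronic acid
Product: 12 2-hydroxy-4-(3-methoxy-5-methylphenoxy)-6-methylbenzaldehyde
Conditions: Cu(OAc)2 (1.0 equiv), pyridine (3 equiv), 4 Å MS, CH2Cl2, air, rt, 24 h
Reagents that add atoms: none (11 is a reactant)
Why: Chan–Lam O-arylation is selective for the 4-OH, because the 2-OH is chelated to the CHO and the 4-OH is more acidic. This places the ether para to the future CH2 site, as in the target.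

**Step 7**
Reactants: 12
Product: 13 [2-hydroxy-4-(3-methoxy-5-methylphenoxy)-6-methylphenyl]methanol
Conditions: NaBH4, MeOH, 0 °C, 20 min; aq. NH4Cl
Reagents that add atoms: none (hydride only)
Why: Chemoselective aldehyde reduction gives the o-hydroxybenzyl alcohol, the o-quinone methide precursor.

**Step 8**
Reactants: 13; 9 (2.5 equiv)
Product: 14 (R)-2-{4-[2-hydroxy-4-(3-methoxy-5-methylphenoxy)-6-methylbenzyl]-2-methoxyphenyl}-6-methylheptan-2-ol
Conditions: hν (310 nm, quartz), MeCN/H2O 4:1, 25 °C, 3 h, no acid or base
Reagents that add atoms: none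
Why: Proposed new method: photodehydration of the salicyl alcohol by excited-state intramolecular proton transfer gives the o-quinone methide. It is intercepted by the aryl-B(pin/OH)2, via a cyclic salicyl boronate, by Petasis-type 1,4-transfer of the aryl group to the exocyclic CH2. The closest known reactions are the photogeneration of o-quinone methides from o-hydroxybenzyl alcohols and the addition of arylboronic acids to o-quinone methides. The conditions are acid-free, the benzylic carbon is fixed by the precursor (no C4/C2/C6 ambiguity), and the tertiary benzylic carbinol is neither ionised nor racemised.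

**Step 9**
Reactants: 14
Product: 15 target, (R)-2-{4-[2-hydroxy-4-(3-hydroxy-5-methylphenoxy)-6-methylbenzyl]-2-hydroxyphenyl}-6-methylheptan-2-ol
Conditions: NaSEt (6 equiv), DMF, 130 °C, 4 h; aq. NH4Cl to pH ~6
Reagents that add atoms: none (MeSEt is lost)
Why: SN2 thiolate demethylation of both aryl methyl ethers under basic conditions avoids BBr3, which would ionise or racemise the tertiary benzylic alcohol. The stereocenter has no mechanism for epimerisation here.

**Checks performed**
- Target match: ring A is 3-OH-5-Me-phenyl; ring B has OAr, Me, CH2Ar and OH in the target pattern (from orcylaldehyde); ring C is para-CH2, ortho-OH to the carbinol, with the (R) C(Me)(OH)(CH2)3CHMe2 side chain.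
- Stereocenter: set once, in Step 4, and carried untouched through Steps 5–9.
- Descriptor: the SMILES order [aryl, Me, O, chain] is "@" in 8, 9, 14 and 15, which corresponds to (R).
- Atom balance: C8 chain (3) + aryl (7) gives 8; all later steps add only B, aryl or CH2 units, and demethylation removes two CH3.

## Compound list
1 | (R)-2-methyloxirane | C[C@@H]1CO1 | starting material
2 | isopentylmagnesium bromide | [Mg](Br)CCC(C)C | starting material
3 | (R)-6-methylheptan-2-ol | C[C@@H](O)CCCC(C)C | intermediate
4 | 2,4,6-triisopropylbenzoyl chloride | CC(C)c1cc(C(C)C)c(C(=O)Cl)c(C(C)C)c1 | starting material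
5 | (R)-6-methylheptan-2-yl 2,4,6-triisopropylbenzoate | C[C@@H](OC(=O)c1c(C(C)C)cc(C(C)C)cc1C(C)C)CCCC(C)C | intermediate
6 | 4-bromo-1-iodo-2-methoxybenzene | COc1cc(Br)ccc1I | starting material
7 | 2-(4-bromo-2-methoxyphenyl)-Bpin | COc1cc(Br)ccc1B1OC(C)(C)C(C)(C)O1 | intermediate
8 | (R)-2-(4-bromo-2-methoxyphenyl)-6-methylheptan-2-ol | COc1cc(Br)ccc1[C@](C)(O)CCCC(C)C | intermediate
9 | (R)-2-[2-methoxy-4-(Bpin)phenyl]-6-methylheptan-2-ol | COc1cc(B2OC(C)(C)C(C)(C)O2)ccc1[C@](C)(O)CCCC(C)C | intermediate
10 | 2,4-dihydroxy-6-methylbenzaldehyde | Cc1cc(O)cc(O)c1C=O | starting material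
11 | (3-methoxy-5-methylphenyl)boronic acid | COc1cc(C)cc(B(O)O)c1 | starting material
12 | 2-hydroxy-4-(3-methoxy-5-methylphenoxy)-6-methylbenzaldehyde | Cc1cc(OC)cc(Oc2cc(C)c(C=O)c(O)c2)c1 | intermediate
13 | [2-hydroxy-4-(3-methoxy-5-methylphenoxy)-6-methylphenyl]methanol | Cc1cc(OC)cc(Oc2cc(C)c(CO)c(O)c2)c1 | intermediate
14 | bis-methyl ether diarylmethane | COc1cc(C)cc(Oc2cc(C)c(Cc3ccc([C@](C)(O)CCCC(C)C)c(OC)c3)c(O)c2)c1 | intermediate
15 | target | Cc1cc(O)cc(Oc2cc(C)c(Cc3ccc([C@](C)(O)CCCC(C)C)c(O)c3)c(O)c2)c1 | target

**Total steps:** 9. **Longest linear sequence:** 6 (1 → 3 → 5 → 8 → 9 → 14 → 15, counting Steps 1, 2, 4, 5, 8, 9).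

## Three steps most likely to fail
1. **Step 8 (proposed new photochemical o-quinone methide arylation).** Competing o-QM hydration or dimerisation, poor aryl transfer from the pinacol ester, and photoionisation of the tertiary benzylic alcohol are the risks.
 *Fallback (known chemistry):* protect the phenol of 13 as its TBS ether and convert the benzylic alcohol to the bromide (CBr4/PPh3). Then do a Pd-catalysed Suzuki–Miyaura coupling of that benzyl bromide with 9, and remove the TBS group (TBAF) before Step 9.
2. **Step 4 (lithiation–borylation of an aliphatic secondary TIB ester with a hindered, ortho-alkoxy aryl Bpin).** The risks are incomplete α-lithiation, Br/Li exchange on the aryl bromide, and the opposite stereochemical sense.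
 *Fallback:* carry out the stereoretentive α-lithiation of the secondary (R)-alkyl carbamate and transmetalate to zinc. Follow with Pd-catalysed Negishi arylation using aryl iodide 6 (keeping the C–O bond), then cleave the tertiary carbamate.
3. **Step 9 (hot thiolate demethylation of both aryl methyl ethers, including the hindered ring C OMe).** Incomplete cleavage or decomposition at 130 °C are the risks.
 *Fallback:* redo Steps 3–6 with benzyl ethers in place of OMe: ring A boronic acid as the OBn analogue and ring C as the OBn analogue of 6. Then remove both with H2, Pd/C in EtOAc at rt, which is neutral and leaves the tertiary alcohol intact.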